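Take the stall as the quantity to reckon.

| setting | green | ochre | midnight | noon |
|---|---|---|---|---|
| starting material | 0.81 M | 0.81 M | 0.81 M | 0.81 M |
| other conformer | 0.25 equiv | 0.25 equiv | 0.250 equiv | 0.250 equiv |
| catalyst | 0.21 mol% | 0.21 mol% | 0.21 mol% | 0.21 mol% |
| added ligand | 3.6 mM | 7.7 mM | 2.5 mM | 5.0 mM |
| remark | run made earlier | run made earlier |  |  |
| time |  |  | 50 min | 50 min |

| run | time / min | target / % | other conformer / % | isomer of the product A / % | starting material / % |
|---|---|---|---|---|---|
| green | 8.00 | 24.2 | 11.1 | 8.6 | 56.1 |
| green | 15.0 | 29.2 | 8.9 | 10.4 | 51.5 |
| green | 25.0 | 35.1 | 8.1 | 12.5 | 48.1 |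
| green | 30.0 | 33.9 | 7.1 | 9.8 | 46.6 |
| green | 40.0 | 38.9 | 6.4 | 12.5 | 46.4 |
| green | 50.0 | 37.8 | 6.5 | 13.5 | 42.8 |
| ochre | 4.00 | 13.3 | 14.0 | 6.5 | 67.9 |
| ochre | 6.00 | 14.0 | 13.8 | 5.5 | 66.9 |
| ochre | 12.0 | 15.2 | 11.8 | 5.3 | 65.9 |
| ochre | 20.0 | 18.4 | 13.0 | 6.3 | 63.2 |
| ochre | 30.0 | 18.2 | 10.6 | 7.8 | 64.3 |
| ochre | 50.0 | 19.6 | 11.3 | 5.9 | 64.3 |

(each reading ± 1 percentage point)

* which of these there is most of at the end, counted by the starting material in it, midnight (other conformer / isomer of the product A / target / starting material)
* which of these there is most of at the end, counted by the starting material in it, noon (other conformer / isomer of the product A / target / starting material)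
* the largest of these amounts at the end, in percent of the starting material and other conformer together charged, midnight
* the largest of these amounts at the end, in percent of the starting material and other conformer together charged, noon

- a reading or a percentage of target counts all its forms, free or not

Both earlier runs climb steeply, then bend and slow. The ochre run has 13.3% target by 4.00 min and ends at 19.6%, while the green run, with less added ligand, has 24.2% by 8.00 min and ends at 37.8%.

The reckoning here supposes that added ligand takes catalyst out one for one, at a rate proportional to c(catalyst) times c(added ligand), while starting material is used at a rate proportional to c(catalyst) times c(starting material). Dividing the two rates removes catalyst and time, so ln c(starting material) falls in fixed proportion to ln c(added ligand). At the stall the ligand has lost one catalyst's worth, 1.70 mM, which gives ratio = ln(charged/left starting material) / ln(c(added ligand)/(c(added ligand) − c(catalyst))).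

Starting material is 80.0% of the charge. The green run gives 0.978 and the ochre run 0.875. Their mean, 0.927, is carried on as the work ratio, the fall of ln c(starting material) per fall of ln c(added ligand). Target is taken as the starting material used, which holds in the green run: 37.2% used against 37.8% read.

Midnight climbs steeply too. Target crosses starting material when the latter has halved, which needs a logarithmic fall of 0.693, reached with added ligand at 47.3% of its charge. The midnight reckoning allows 1.06, more than that, so at 50 min starting material is reckoned near 27.8% and target near 52.2%. The noon reckoning allows 0.385, less than the crossing needs, so at 50 min starting material is reckoned still on top near 54.4%, with target near 25.6%.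

The forecast, on the ground that “the catalyst dies, and it dies faster with more ligand”, named target at 47% for midnight and starting material at 53% for noon. The flask gives target at 48.0% in midnight and starting material at 52.9% in noon.

    starting material ⇌ other conformer (K = 0.150, k = 0.00460 /min)
    starting material + catalyst → catalyst + target (k = 43.0 /M/min)
    catalyst + other conformer → catalyst + isomer of the product A (k = 68.0 /M/min)
    target + catalyst ⇌ isomer of the product B + catalyst, rate k4*[catalyst]*[target] forward; the back reaction follows from the equilibrium constant (K = 4.80, k = 5.10 /M/min)
    catalyst + target ⇌ idle complex A (K = 0.450 /M, k = 0.0260 /M/min)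
    catalyst + added ligand ⇌ idle complex B (K = 11000 /M, k = 47.0 /M/min)

The gap of 20 percentage points in target between midnight and noon comes from the difference in added ligand. Read back from the starting material left at 50 min, the work ratio is 0.876 in midnight, below the carried 0.927, and 0.994 in noon, above it. Midnight is not at rest at that time: its starting material goes on from 29.5% at 50.0 min to 1.51% at 500 min. The neighbour flask with 0.53 mol% of catalyst holds 4.29 mM of it, more than its 2.5 mM of added ligand, so the logarithm has no value and ligand is the limiting reagent. Added ligand falls to 6.14% of its charge, free catalyst stays at 36.0%, and starting material ends at 1.12%.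

(The readings stem from a simulated flask from invented constants, and the scatter is random.)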